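**Retrosynthetic overview**

1. The target is triacontan-30-olide, a single 31-membered lactone ring (ring O, carbonyl C1, methylenes C2–C30, with C30 on the ring O); it is achiral and fully saturated.
2. Last disconnection: ring bond C26–C27, closed by a one-pot hydroboration / intramolecular C(sp3)–C(sp3) B-alkyl Suzuki coupling of 4-bromobutyl hexacos-25-enoate. This is the only ring formed, it is formed last, and it arrives at the saturated oxidation level.
3. Enabling feature: the ring O sits exactly four methylenes (C30–C27) from C26. C27 can therefore be the primary bromide of a 4-bromobutyl ester and C26 the terminal carbon of a C25=C26 vinyl group. Both are unhindered primary carbons on a substituent-free, strain-free polymethylene ring whose only functional group is the ester.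
4. Ester C30–O bond: carboxylate O-alkylation of hexacos-25-enoic acid with 1,4-dibromobutane.
5. C26 acid: copper-catalysed sp3–sp3 coupling (C15–C16) of 15-bromopentadecanoic acid, obtained by HBr opening of the 16-membered pentadecanolide, with undec-10-enylmagnesium bromide (C15 + C11 + C4 = C30).

Key step: step 4

Remark on the chemistry: the target has no stereocentre and no double bond, so no stereocontrol is required anywhere; atom numbers are those of line 1.

**Route**

Step 1
Reactants: 1 pentadecanolide (oxacyclohexadecan-2-one)
Product: 2 15-bromopentadecanoic acid
Conditions: 48% aq HBr, AcOH, conc. H2SO4 (cat.), reflux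
Reagents that add atoms: hydrogen bromide, Br
Why: Acid-mediated lactone opening in which the protonated ester (or the derived ω-hydroxy acid) undergoes SN2 displacement by bromide at the primary C15–O carbon, a standard conversion of a macrolide into an ω-bromo acid that should incorporate HBr completely.

Step 2
Reactants: 2 15-bromopentadecanoic acid; 3 11-bromoundec-1-ene
Product: 5 hexacos-25-enoic acid, via undec-10-enylmagnesium bromide 4 (not isolated)
Conditions: 3 (2.5 equiv), Mg, THF, rt→40 °C; then added to 2, THF, −20 °C; Li2CuCl4 (5 mol%), −20 °C→rt; 1 M HCl work-up
Reagents that add atoms: none
Why: Copper-catalysed (Li2CuCl4) sp3–sp3 cross-coupling of a primary alkyl Grignard reagent with a primary alkyl bromide; the first equivalent of 4 should convert 2 into its bromomagnesium carboxylate, which is inert to the Grignard reagent, and the terminal alkene is a spectator.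

Step 3
Reactants: 5 hexacos-25-enoic acid; 6 1,4-dibromobutane
Product: 7 4-bromobutyl hexacos-25-enoate
Conditions: 6 (8 equiv), K2CO3 (1.5 equiv), DMF/THF, 50 °C; excess 6 removed by Kugelrohr distillation
Reagents that add atoms: none
Why: SN2 O-alkylation of the potassium carboxylate by a primary dibromide, in which the large excess of 6 should suppress a second alkylation to the butane-1,4-diyl diester while the terminal alkene and the remaining C–Br bond are untouched.

Step 4
Reactants: 7 4-bromobutyl hexacos-25-enoate
Product: 9 triacontan-30-olide (target), via B-alkyl-9-BBN borane 8 (not isolated)
Conditions: 9-BBN (1.05 equiv), THF, 0 °C→rt; then syringe-pump addition (12 h) into Pd(OAc)2 (10 mol%), PCy3 (20 mol%), K3PO4·H2O (3 equiv), THF, rt→40 °C, ca. 2 mM final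
Reagents that add atoms: none
Why: Proposed new method: 9-BBN should add anti-Markovnikov to the terminal C25=C26 alkene to give the primary C26–B borane 8 without touching the ester or the C27–Br bond; Pd(0)/PCy3 then inserts into the primary C27–Br bond by SN2-type oxidative addition, the hydroxide-activated borate (from K3PO4·H2O) transfers the C26 alkyl group to the same palladium, and reductive elimination from the resulting 32-membered dialkylpalladacycle forms the C26–C27 bond. The closest known reaction types are the Pd(OAc)2/PCy3-catalysed room-temperature Suzuki coupling of β-hydrogen-bearing primary alkyl bromides with B-alkyl-9-BBN reagents (intermolecular, ester-tolerant) and the intramolecular B-alkyl Suzuki macrocyclisation onto alkenyl halides; their combination in a C(sp3)–C(sp3) macrocyclisation is the new element. The one ring closed is the 31-membered lactone, by end-to-end union of two primary sp3 termini of a single chain, so no Baldwin or transannular constraint applies and the ring is strain-free. No stereocentre is formed and the product is already at the saturated oxidation level of the target. The step needs regioselective hydroboration (secured by 9-BBN on a monosubstituted alkene), cross-coupling faster than β-hydride elimination from the alkylpalladium intermediate (secured by the bulky, electron-rich PCy3 at low temperature) and ring closure faster than chain-to-chain coupling (secured by pseudo-dilution, a raised catalyst loading so that 8 does not accumulate, and the unhindered, substituent-free polymethylene tether). The ester should survive because the hydrated phosphate base is too mild to saponify or transesterify it at these temperatures.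

**Compound list**

1 | pentadecanolide (oxacyclohexadecan-2-one) | O=C1CCCCCCCCCCCCCCO1 | starting material
2 | 15-bromopentadecanoic acid | OC(=O)CCCCCCCCCCCCCCBr | intermediate
3 | 11-bromoundec-1-ene | C=CCCCCCCCCCBr | starting material
4 | undec-10-enylmagnesium bromide | C=CCCCCCCCCC[Mg]Br | intermediate
5 | hexacos-25-enoic acid | OC(=O)CCCCCCCCCCCCCCCCCCCCCCCC=C | intermediate
6 | 1,4-dibromobutane | BrCCCCBr | starting material
7 | 4-bromobutyl hexacos-25-enoate | BrCCCCOC(=O)CCCCCCCCCCCCCCCCCCCCCCCC=C | intermediate
8 | 4-bromobutyl 26-(9-borabicyclo[3.3.1]nonan-9-yl)hexacosanoate | BrCCCCOC(=O)CCCCCCCCCCCCCCCCCCCCCCCCCB1C2CCCC1CCC2 | intermediate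
9 | triacontan-30-olide (oxacyclohentriacontan-2-one) | O=C1CCCCCCCCCCCCCCCCCCCCCCCCCCCCCO1 | target

**Step count and risks**

Total step count: 4. Longest linear sequence: 4 steps (1 → 2 → 5 → 7 → 9); the Grignard reagent 4 is made and consumed within step 2.

Steps most likely to fail:

Step 4 (Proposed new method). Chain-to-chain coupling may overtake ring closure if catalytic turnover is slower than the addition, and β-hydride elimination from the alkylpalladium intermediate or hydrolytic loss of the borane may compete at high dilution. The fallback closes the same C26–C27 bond by ring-closing olefin metathesis and then saturates it. It sets out from compound 2. Under the conditions of step 2, 2 would be coupled with dodec-11-enylmagnesium bromide F1 (from commercial 12-bromododec-1-ene and Mg) to give heptacos-26-enoic acid F2. Esterification with pent-4-en-1-ol (EDC·HCl, DMAP, CH2Cl2) would give pent-4-enyl heptacos-26-enoate F3. Ring-closing metathesis (second-generation Grubbs catalyst, CH2Cl2, 40 °C, ca. 1 mM) should give triacont-26-en-30-olide F4 as an E/Z mixture. Hydrogenation (H2, Pd/C, EtOAc) would converge both isomers on compound 9, where the fallback rejoins the route.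

Step 2. The bromomagnesium carboxylate of 2 may precipitate, and the Grignard reagent may then be diverted into homocoupling or bromine–magnesium exchange instead of cross-coupling. The fallback moves to a neutral ester and a soft organozinc partner, and sets out from compound 2. Fischer esterification (MeOH, cat. H2SO4, reflux) would give methyl 15-bromopentadecanoate F5. Compound 3 would be converted into undec-10-enylzinc bromide F6 (Zn dust, cat. I2, DMA, 80 °C). An alkyl–alkyl Negishi coupling of F5 and F6 (Pd2(dba)3, PCyp3, N-methylimidazole, THF/NMP, 80 °C) should give methyl hexacos-25-enoate F7. Saponification (LiOH, THF/H2O, then HCl) returns the route at compound 5.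

Step 3. The bromide terminus of the product may be attacked by a second carboxylate (over-alkylation to the diester), and the sparingly soluble potassium soap may react sluggishly. The fallback forms the acyl–oxygen bond instead of the alkyl–oxygen bond. It sets out from compound 5, which would be esterified with commercial 4-bromobutan-1-ol under Steglich conditions (DCC, cat. DMAP, CH2Cl2, 0 °C→rt). This returns the route directly at compound 7; no new compound is made (F0).

**Further compounds**

F1 | step 4 | dodec-11-enylmagnesium bromide | C=CCCCCCCCCCC[Mg]Br
F2 | step 4 | heptacos-26-enoic acid | OC(=O)CCCCCCCCCCCCCCCCCCCCCCCCC=C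
F3 | step 4 | pent-4-enyl heptacos-26-enoate | C=CCCCOC(=O)CCCCCCCCCCCCCCCCCCCCCCCCC=C
F4 | step 4 | (E)-triacont-26-en-30-olide (E shown; the Z isomer is expected alongside) | O=C1CCCCCCCCCCCCCCCCCCCCCCCC/C=C/CCCO1
F5 | step 2 | methyl 15-bromopentadecanoate | COC(=O)CCCCCCCCCCCCCCBr
F6 | step 2 | undec-10-enylzinc bromide | C=CCCCCCCCCC[Zn]Br
F7 | step 2 | methyl hexacos-25-enoate | COC(=O)CCCCCCCCCCCCCCCCCCCCCCCC=C
F0 | step 3 | none | none
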